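**Assumption:** the target has no stereocentres and no stereogenic alkene (the prenyl C=C carries two identical methyls), so it is achiral. The "single enantiomer" requirement is therefore moot and no stereocontrol is needed.

## Retrosynthetic overview

1. The target comes from its tetra-TBS ether 9 by buffered fluoride desilylation, so no acid ever touches the prenyl ether.
2. The pyranone ring (O1–C2 and C3–C4 bonds) is made in one step by Rh-catalysed oxidative C–H/O–H annulation of salicylaldehyde 8 with internal alkyne 6. Alkyne 6 already carries the intact CH2–O–prenyl chain, so there is no flavone C3-functionalisation and no late O-prenylation.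
3. Alkyne 6 comes from Sonogashira coupling of aryl bromide 5 with prenyl propargyl ether 3 (propargyl alcohol + prenyl bromide).
4. Rings A and B are purchased (2,4,6-trihydroxybenzaldehyde, 4-bromocatechol). Ring C is the only ring formed, in the penultimate step.

## Route

**Step 1**
Reactants: 1 propargyl alcohol; 2 prenyl bromide (1-bromo-3-methylbut-2-ene)
Product: 3 prenyl propargyl ether (3-methyl-1-(prop-2-yn-1-yloxy)but-2-ene)
Conditions: NaH (1.05 equiv), THF, 0 °C; then 2, TBAI (cat.), 0 °C→rt
Reagents that add atoms: none (both partners are numbered reactants)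
Why: Williamson ether synthesis; one equivalent of NaH deprotonates only the O–H (pKa ~14 versus ~25 for the alkyne C–H) and the alkoxide displaces the primary allylic bromide by SN2.

**Step 2**
Reactants: 4 4-bromocatechol (4-bromobenzene-1,2-diol)
Product: 5 4-bromo-1,2-bis(tert-butyldimethylsilyloxy)benzene
Conditions: TBSCl (2.3 equiv), imidazole (3 equiv), DMF, rt
Reagents that add atoms: TBSCl, CC(C)(C)[Si](C)(C)Cl
Why: standard imidazole-promoted phenol silylation, which masks the oxidation-prone catechol for the Cu(II)-mediated key step.

**Step 3**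
Reactants: 5 4-bromo-1,2-bis(TBSO)benzene; 3 prenyl propargyl ether
Product: 6 4-[3-(3-methylbut-2-en-1-yloxy)prop-1-yn-1-yl]-1,2-bis(tert-butyldimethylsilyloxy)benzene
Conditions: Pd(PhCN)2Cl2 (3 mol %), [t-Bu3PH]BF4 (6 mol %), CuI (2 mol %), i-Pr2NH, dioxane, rt→40 °C, degassed
Reagents that add atoms: none
Why: Sonogashira coupling with a bulky electron-rich phosphine that activates the electron-rich aryl bromide near rt; the mild amine conditions avoid aryl-silyl cleavage and propargyl→allenyl isomerisation, and a dialkyl prenyl ether is not ionised by Pd(0).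

**Step 4**
Reactants: 7 2,4,6-trihydroxybenzaldehyde
Product: 8 2-hydroxy-4,6-bis(tert-butyldimethylsilyloxy)benzaldehyde
Conditions: TBSCl (2.05 equiv), imidazole (2.5 equiv), THF/CH2Cl2, 0 °C
Reagents that add atoms: TBSCl, CC(C)(C)[Si](C)(C)Cl
Why: chelation-controlled selective silylation; once the 4-OH and one ortho-OH are silylated, the remaining ortho-OH is locked in an intramolecular hydrogen bond to the CHO and is left free, as in the analogous selective bis-MOM/benzyl protections of this aldehyde.

**Step 5 (key step)**
Reactants: 8 2-hydroxy-4,6-bis(TBSO)benzaldehyde; 6 aryl propargyl-ether alkyne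
Product: 9 2-[3,4-bis(tert-butyldimethylsilyloxy)phenyl]-5,7-bis(tert-butyldimethylsilyloxy)-3-{[(3-methylbut-2-en-1-yl)oxy]methyl}-4H-chromen-4-one
Conditions: [RhCl(cod)]2 (2 mol %), 1,2,3,4-tetraphenylcyclopentadiene (8 mol %), Cu(OAc)2·H2O (2.1 equiv), o-xylene, 130 °C, N2 (or [Cp*RhCl2]2 as precatalyst)
Reagents that add atoms: none (Cu(OAc)2 is only the terminal oxidant; the aldehyde H and phenol H are lost)
Why: Rh(III)-catalysed oxidative C–H/O–H annulation of a salicylaldehyde with an internal alkyne (Satoh–Miura-type chromone synthesis), in which hydroxyl-directed aldehyde C–H rhodation gives an acyl-rhodacycle, the aryl/alkyl alkyne inserts with the acyl group going to the CH2OR-bearing carbon and Rh to the aryl-bearing carbon, and C–O reductive elimination closes the pyranone with the aryl at C2 and CH2O-prenyl at C3.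

**Step 6**
Reactants: 9 tetra-TBS flavone
Product: 10 ophioglonol prenyl ether (2-(3,4-dihydroxyphenyl)-5,7-dihydroxy-3-{[(3-methylbut-2-en-1-yl)oxy]methyl}-4H-chromen-4-one)
Conditions: TBAF (4.5 equiv), AcOH (5 equiv), THF, 0 °C→rt; pH 5–6 aqueous work-up
Reagents that add atoms: none
Why: fluoride-mediated cleavage of the four aryl silyl ethers under AcOH buffering (which prevents phenoxide/catecholate air oxidation) leaves the prenyl ether and the chromone untouched.

## Compound list

1 | propargyl alcohol | C#CCO | starting material
2 | prenyl bromide | CC(C)=CCBr | starting material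
3 | prenyl propargyl ether | C#CCOCC=C(C)C | intermediate
4 | 4-bromocatechol | Oc1ccc(Br)cc1O | starting material
5 | 4-bromo-1,2-bis(TBSO)benzene | CC(C)(C)[Si](C)(C)Oc1ccc(Br)cc1O[Si](C)(C)C(C)(C)C | intermediate
6 | 4-[3-(prenyloxy)prop-1-ynyl]-1,2-bis(TBSO)benzene | CC(C)=CCOCC#Cc1ccc(O[Si](C)(C)C(C)(C)C)c(O[Si](C)(C)C(C)(C)C)c1 | intermediate
7 | 2,4,6-trihydroxybenzaldehyde | O=Cc1c(O)cc(O)cc1O | starting material
8 | 2-hydroxy-4,6-bis(TBSO)benzaldehyde | O=Cc1c(O)cc(O[Si](C)(C)C(C)(C)C)cc1O[Si](C)(C)C(C)(C)C | intermediate
9 | 5,7,3',4'-tetrakis(TBSO)-3-(prenyloxymethyl)flavone | CC(C)=CCOCc1c(-c2ccc(O[Si](C)(C)C(C)(C)C)c(O[Si](C)(C)C(C)(C)C)c2)oc2cc(O[Si](C)(C)C(C)(C)C)cc(O[Si](C)(C)C(C)(C)C)c2c1=O | intermediate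
10 | ophioglonol prenyl ether | CC(C)=CCOCc1c(-c2ccc(O)c(O)c2)oc2cc(O)cc(O)c2c1=O | target

## Summary

**Total steps:** 6 (convergent).
**Longest linear sequence:** 4 steps (1/2 → 3 → 6 → 9 → 10, or equally 4 → 5 → 6 → 9 → 10).

**Three steps most likely to fail, with fallbacks:**

1. **Step 5 (Rh annulation).** Risks are wrong alkyne-insertion regiochemistry (ether-oxygen chelation), Rh-mediated chemistry of the 1,6-enyne embedded in 6, decarbonylation, steric hindrance from the 6-OTBS group, and partial silyl loss at 130 °C.
   Fallback: abandon the C–H annulation. Add the lithium acetylide of 4-ethynyl-1,2-bis(TBSO)benzene to the fully silylated aldehyde, oxidise to the ynone, and run an ICl-induced 6-endo iodocyclisation to the 3-iodoflavone. Then attach the intact side chain by Suzuki–Miyaura coupling with potassium [(prenyloxy)methyl]trifluoroborate.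

2. **Step 4 (selective bis-silylation).** Risks are mono/bis/tris mixtures and silyl migration.
   Fallback: change the protecting-group strategy to the well-behaved 2-hydroxy-4,6-bis(methoxymethoxy)benzaldehyde (with a bis-MOM bromocatechol partner). The endgame then becomes a non-protic aryl-MOM cleavage (TMSOTf/2,2'-bipyridyl, then water) instead of fluoride, so the acid-sensitive prenyl ether is still not exposed to protic acid.

3. **Step 3 (Sonogashira on an electron-rich aryl bromide).** Risks are sluggish oxidative addition, Glaser dimerisation of 3, and propargyl/allenyl isomerisation.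
   Fallback: reverse the polarity. Prepare 4-ethynyl-1,2-bis(TBSO)benzene by Corey–Fuchs homologation of 3,4-bis(TBSO)benzaldehyde, and alkylate its lithium acetylide with prenyl chloromethyl ether (ClCH2OCH2CH=CMe2) to give 6 directly, forming the C(sp)–CH2 bond instead of the aryl–C(sp) bond.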